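## The problem

Ocophyllal B (22) is a 2-aryl-3-methylbenzofuran whose benzo ring (ring A) is fused to the furan (ring B) through C3a and C7a. Ring A carries a methoxy group at C7 and a formyl group at C5, with hydrogens only at C4 and C6. The target has no stereocentre; the sp3 centres that appear on the way (in 3, 5 and 16) are racemic, are erased later, and neither can nor need control anything. The difficulty is regiochemical: the C7 oxygen and the C5 one-carbon branch must sit meta to each other on a ring already flanked by the furan. Substitution of a preformed 7-oxygenated benzofuran would not address C5 cleanly, so the pattern is better built into ring A as it is closed. The aryl aldehyde will not survive organolithium reagents or strong base, and is therefore carried as a silyl-protected primary alcohol until the last step. The electron-rich furan and trimethoxyphenyl rings limit the use of strong acids and oxidants, and one intermediate is a polymerisation-prone vinyl ketone. The enabling feature is the C5=C6 bond of ring A, which lies between C7 (oxygen-bearing, bonded to C7a) and C5 (branch-bearing, reached from C3a through C4). A vinyl ketone on C7a and a 2-substituted allyl group on C3a of a furan place both ends of that bond within reach, and the cyclic dienone formed is simply the keto tautomer of the C7 phenol.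

## Retrosynthesis

**Endgame (22 ← 21 ← 20 ← 19).** The formyl group of 22 is taken back to the benzylic alcohol 21, this to its silyl ether 20, and the C7 methyl ether to the phenol 19 (cut of the O–CH3 bond). Keeping C5 at the alcohol oxidation level under a silyl group is preferred to carrying an aldehyde or an ester: an aldehyde would not pass the organometallic steps, and a carbonyl-substituted alkene would be a poor metathesis partner. The forward reactions only have to distinguish a phenol from a silyl ether and then oxidise a benzylic alcohol.

**Ring A (19 ← 18 ← 17).** The phenol 19 is the enol form of the 4H-benzofuran-7-one 18, and in 18 the C5=C6 double bond is cut by a metathesis transform to the dienone 17. The neighbouring cuts of ring A (C7–C7a by acylation, or C4–C5 and C6–C7 by an anionic annulation) either bring C5 in at the wrong oxidation level or stack several bond-forming events into one flask. Cutting C5=C6 leaves two arms that each carry one of the two ring-A substituents, so the 5,7-pattern is fixed by connectivity alone. The precursor 17 has no ring A, only a tetrasubstituted furan. The forward step must close a six-membered ring between an electron-poor vinyl ketone and a 1,1-disubstituted alkene faster than the enone oligomerises.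

**Acyl arm (17 ← 16 ← 13 + 14).** The C7–C7a bond is cut between the furan α-carbon and the carbinol carbon of 16, leading to the 2-lithiofuran 15 (from 13) and acrolein 14. The ketone 17 then follows by oxidation of the doubly activated alcohol 16. The alternative of acylating the furan with an acrylic acid derivative invites conjugate addition. Addition to the aldehyde followed by mild oxidation asks only that the single free α-position of 13 be metallated selectively.

**Allyl arm (13 ← 8 + 10; 10 ← 9).** The C4–C5 bond is cut between the furylmethyl carbon and the alkene carbon, giving the furylmethyl bromide 8 and the alkenyl bromide 10, which is the silyl ether of 2-bromoprop-2-en-1-ol 9. In the forward sense 10 becomes the nucleophile (via 11 and 12) and 8 the electrophile. The reverse assignment of polarity is held in reserve. This cut is preferred to one at C3a–C4, which would need a 3-metallated or 3-halogenated furan that is much harder to reach.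

**Functional group changes at C4 (8 ← 7 ← 6).** The bromide 8 comes from the alcohol 7 and this from the furan-3-carboxylate 6. The ester carbon of 6 thus becomes C4 of the target, and the ester also makes the furan easy to construct.

**Furan ring (6 ← 5 ← 3 + 4; 3 ← 1 + 2).** The furan of 6 is opened across the O–C bonds to the 1,4-keto aldehyde 5. Its formyl carbon (the later C7a) is cut off as ethyl formate 4, leaving the keto ester 3. The bond between C3 and C3a is then cut to the enolate of the propiophenone 1 and ethyl bromoacetate 2. Ketone 1 supplies the aryl group, C2, C3 and the C3 methyl group in one piece. The methyl group also helps the formylation: the ketone α-carbon of 3 is tertiary, so only the ester methylene can give a stable formyl enolate.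

## Roads not taken

**Alternative 1:** Ring B is cut at O1–C2 and C2–C3. In the forward sense a carbonate base expels sulfinate from the phenolic sulfone A2 to give an ortho-quinone methide. The ylide of the benzylsulfonium salt A3 adds to its methide carbon, and the phenoxide then displaces the sulfide to close the trans-dihydrobenzofuran A1.
- Merits: both aromatic rings are bought with their substituents in place, so the regiochemistry of ring A is never at issue, and the route is convergent. In step count it is very probably shorter than the chosen plan.
- Weak points: A1 is at the wrong oxidation level. Its two stereocentres are made only to be destroyed by a later dehydrogenation of ring B with a quinone-type oxidant, on a substrate with two electron-rich arenes and an acetal. A quinone methide with a methyl group on the methide carbon can drain away to the ortho-vinylphenol by hydrogen shift. A2 itself needs an ortho-(1-sulfonylethyl)ation of a para-substituted guaiacol that is not trivial.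
- Comparison: this road wins on brevity and convergence. The chosen plan offers in return a ring closure that delivers the aromatic benzofuran directly, no late oxidation of the heterocycle, and no intermediate as short-lived as an alkyl-substituted quinone methide.

**Alternative 2:** Ring A is cut at C4–C5 and C6–C7. A lithium amide base deprotonates the methyl group next to the ester of the furoate A5. The lateral anion adds to the vinyl sulfoxide A6 (C4–C5), the resulting sulfinyl carbanion closes onto the ester (C6–C7), and loss of the sulfenic acid aromatises ring A to the phenol A4.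
- Merits: ring A, the C7 oxygen and the C5 carbon at the aldehyde oxidation level (as an acetal) arrive in one flask. The endgame is then only O-methylation and acetal hydrolysis, one step shorter than the endgame of the chosen plan and without a final oxidation.
- Weak points: three events (conjugate addition, Dieckmann-type acylation, elimination) must succeed in sequence. The acceptor A6 is β-substituted and only moderately electrophilic, while the nucleophile is a hindered, delocalised furoate anion that can instead attack the ester of a second molecule of A5. The fully substituted furoate A5 is no easier to make than furan 13.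
- Comparison: the endgame is better here. The chosen plan spreads the same bond construction over individually reliable steps, and its ring closure has close analogy in aromatising metatheses.

**Alternative 3:** Ring A is cut at C7–C7a. The aldehyde A9 is condensed with a succinic diester (Stobbe condensation) to the half-ester A8. Under the classical hot anhydride/carboxylate conditions its activated acid carbon attacks the free furan α-position, closing ring A as the acetoxy ester A7.
- Merits: the chemistry is classical and needs no transition metal. The cyclisation uses the most nucleophilic position of the furan. A9 is one oxidation away from alcohol 7 of the chosen route. In step count this road is as short as the chosen plan, perhaps a step shorter.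
- Weak points: only the E half-ester can cyclise. The C5 carbon arrives as an ester, so the endgame needs acetate cleavage, O-methylation, a hydride reduction and a re-oxidation. The electron-rich furan must tolerate hot acylating conditions.
- Comparison: the two plans are close. The chosen plan brings the branch in at the alcohol oxidation level, closes the ring under neutral conditions, and cannot depend on alkene geometry because both alkenes are terminal.

Key step: step 9

Remark: the sp3 stereocentres of 3, 5 and 16 are formed without control; all are erased before the achiral target, so these compounds are handled as racemates or mixtures.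

## Route

Step 1
Reactants: 1 1-(3,4,5-trimethoxyphenyl)propan-1-one; 2 ethyl bromoacetate
Product: 3 ethyl 3-methyl-4-oxo-4-(3,4,5-trimethoxyphenyl)butanoate (racemic)
Conditions: LiN(SiMe3)2, THF, −78 °C; then 2, −78 °C → rt
Reagents that add atoms: none
Why: Alkylation of a kinetic lithium ketone enolate with a reactive α-halo ester (enolate SN2 alkylation); the aryl ethyl ketone can enolise on one side only, and the tertiary α-hydrogen of the product resists a second alkylation. The new stereocentre is racemic and later becomes sp2.

Step 2
Reactants: 3 ethyl 3-methyl-4-oxo-4-(3,4,5-trimethoxyphenyl)butanoate; 4 ethyl formate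
Product: 6 ethyl 4-methyl-5-(3,4,5-trimethoxyphenyl)furan-3-carboxylate, via formyl keto ester 5 (not isolated)
Conditions: NaH, EtOH (cat.), THF, 0 °C → rt; then TsOH·H2O (excess), PhMe, 80 °C
Reagents that add atoms: none
Why: Crossed Claisen formylation followed by Paal–Knorr cyclodehydration. Formylation at the tertiary ketone α-carbon would give a non-enolisable adduct that reverts, whereas the ester methylene gives a stabilised sodium enolate. Acid then closes the 1,4-keto aldehyde 5 to the only possible furan.

Step 3
Reactants: 6 ethyl 4-methyl-5-(3,4,5-trimethoxyphenyl)furan-3-carboxylate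
Product: 7 [4-methyl-5-(3,4,5-trimethoxyphenyl)furan-3-yl]methanol
Conditions: LiAlH4, THF, 0 °C; then H2O
Reagents that add atoms: none
Why: Hydride reduction of an ester to the primary alcohol; the furan and the aryl methyl ethers are inert to LiAlH4.

Step 4
Reactants: 7 [4-methyl-5-(3,4,5-trimethoxyphenyl)furan-3-yl]methanol
Product: 8 4-(bromomethyl)-3-methyl-2-(3,4,5-trimethoxyphenyl)furan
Conditions: PBr3, pyridine (cat.), Et2O, 0 °C; used crude at once
Reagents that add atoms: phosphorus tribromide, BrP(Br)Br
Why: Conversion of an alcohol into the bromide through its phosphite ester (SN2), the usual way to 3-(bromomethyl)furans. The by-products are removed by aqueous washing, so the solvolysis-prone bromide can go into the coupling without chromatography.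

Step 5
Reactants: 9 2-bromoprop-2-en-1-ol
Product: 10 [(2-bromoprop-2-en-1-yl)oxy](tert-butyl)dimethylsilane
Conditions: TBSCl, imidazole, CH2Cl2, rt
Reagents that add atoms: tert-butyl(chloro)dimethylsilane, CC(C)(C)[Si](C)(C)Cl
Why: Standard silylation of a primary allylic alcohol; the alkenyl bromide does not react.

Step 6
Reactants: 10 [(2-bromoprop-2-en-1-yl)oxy](tert-butyl)dimethylsilane; 8 4-(bromomethyl)-3-methyl-2-(3,4,5-trimethoxyphenyl)furan
Product: 13 tert-butyl(dimethyl)[(2-{[4-methyl-5-(3,4,5-trimethoxyphenyl)furan-3-yl]methyl}prop-2-en-1-yl)oxy]silane, via vinyllithium 11 (not isolated), via vinylmagnesium bromide 12 (not isolated)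
Conditions: 10, t-BuLi (2 equiv), Et2O, −78 °C; MgBr2·OEt2, −78 °C; then CuI (10 mol%), 8, THF, −78 → 0 °C
Reagents that add atoms: none
Why: Bromine–lithium exchange at −78 °C gives the 2-lithioallyl silyl ether, cold enough to hold back β-elimination and silyl shift. Transmetalation to magnesium gives a Grignard reagent that substitutes the activated furylmethyl bromide under CuI catalysis (copper-catalysed Grignard sp2–sp3 cross-coupling).

Step 7
Reactants: 13 tert-butyl(dimethyl)[(2-{[4-methyl-5-(3,4,5-trimethoxyphenyl)furan-3-yl]methyl}prop-2-en-1-yl)oxy]silane; 14 acrolein (prop-2-enal)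
Product: 16 1-[3-(2-{[tert-butyl(dimethyl)silyl]oxymethyl}prop-2-en-1-yl)-4-methyl-5-(3,4,5-trimethoxyphenyl)furan-2-yl]prop-2-en-1-ol (racemic), via 2-lithiofuran 15 (not isolated)
Conditions: n-BuLi, THF, −78 → −20 °C; then 14, −78 °C; then H2O
Reagents that add atoms: none
Why: α-Lithiation of a furan at its only free α-position, the most acidic ring C–H next to the ring oxygen, followed by 1,2-addition of the heteroaryllithium to the enal at low temperature. The carbinol centre is formed without control (racemic) and is removed in step 8.

Step 8
Reactants: 16 1-[3-(2-{[tert-butyl(dimethyl)silyl]oxymethyl}prop-2-en-1-yl)-4-methyl-5-(3,4,5-trimethoxyphenyl)furan-2-yl]prop-2-en-1-ol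
Product: 17 1-[3-(2-{[tert-butyl(dimethyl)silyl]oxymethyl}prop-2-en-1-yl)-4-methyl-5-(3,4,5-trimethoxyphenyl)furan-2-yl]prop-2-en-1-one
Conditions: MnO2 (activated, excess), CH2Cl2, rt; used without delay
Reagents that add atoms: none
Why: MnO2 oxidation of a doubly activated (allylic and furylic) secondary alcohol. The reagent is neutral and heterogeneous, so the silyl ether and the isolated alkene are untouched and the polymerisation-prone vinyl ketone is obtained by simple filtration.

Step 9
Reactants: 17 1-[3-(2-{[tert-butyl(dimethyl)silyl]oxymethyl}prop-2-en-1-yl)-4-methyl-5-(3,4,5-trimethoxyphenyl)furan-2-yl]prop-2-en-1-one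
Product: 19 5-({[tert-butyl(dimethyl)silyl]oxy}methyl)-3-methyl-2-(3,4,5-trimethoxyphenyl)-1-benzofuran-7-ol, via 4H-benzofuran-7-one 18 (not isolated)
Conditions: (H2IMes)(PCy3)Cl2Ru=CHPh (second-generation Grubbs catalyst, 5–10 mol%), CH2Cl2 (0.005 M), 40 °C
Reagents that add atoms: none
Why: Ring-closing olefin metathesis followed by keto–enol aromatisation, the reaction type known from the conversion of ortho-allylaryl vinyl ketones into naphthols and related phenols. After loss of PCy3 the ruthenium alkylidene exchanges its carbene with one terminal alkene of 17, most plausibly the monosubstituted vinyl group, since loading on the 1,1-disubstituted alkene would require a disubstituted alkylidene. The tethered second alkene then adds to give a ruthenacyclobutane, whose cycloreversion forms the C5=C6 bond and a ruthenium methylidene that carries the chain. The six-membered ring A is closed by this single bond between two arms held cis on the adjacent furan carbons C7a and C3a; this pre-organisation and high dilution favour ring closure over cross-metathesis and oligomerisation of the enone. The N-heterocyclic carbene ligand supplies the activity needed for an electron-poor enone and a trisubstituted product alkene. The first-formed dienone 18 has doubly activated C4 hydrogens and should enolise at once to the phenol 19; this aromatisation and the escape of ethene make the closure irreversible. No stereocentre is formed. The 5,7-pattern cannot vary, because the oxygen comes in on the C7a arm and the silyloxymethyl branch on the C3a arm.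

Step 10
Reactants: 19 5-({[tert-butyl(dimethyl)silyl]oxy}methyl)-3-methyl-2-(3,4,5-trimethoxyphenyl)-1-benzofuran-7-ol
Product: 20 tert-butyl{[7-methoxy-3-methyl-2-(3,4,5-trimethoxyphenyl)-1-benzofuran-5-yl]methoxy}dimethylsilane
Conditions: MeI, K2CO3, acetone, reflux
Reagents that add atoms: iodomethane, CI
Why: Williamson O-methylation of a phenoxide; K2CO3 deprotonates only the phenol, and the primary silyl ether is stable to these conditions.

Step 11
Reactants: 20 tert-butyl{[7-methoxy-3-methyl-2-(3,4,5-trimethoxyphenyl)-1-benzofuran-5-yl]methoxy}dimethylsilane
Product: 21 [7-methoxy-3-methyl-2-(3,4,5-trimethoxyphenyl)-1-benzofuran-5-yl]methanol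
Conditions: n-Bu4NF, THF, 0 °C → rt
Reagents that add atoms: none
Why: Fluoride-induced cleavage of a silyl ether, driven by the strength of the Si–F bond; nothing else in the molecule reacts with fluoride.

Step 12
Reactants: 21 [7-methoxy-3-methyl-2-(3,4,5-trimethoxyphenyl)-1-benzofuran-5-yl]methanol
Product: 22 7-methoxy-3-methyl-2-(3,4,5-trimethoxyphenyl)-1-benzofuran-5-carbaldehyde (ocophyllal B)
Conditions: MnO2 (activated, excess), CH2Cl2, rt
Reagents that add atoms: none
Why: MnO2 oxidation of a benzylic alcohol stops at the aldehyde and leaves the electron-rich benzofuran and the C3 methyl group alone.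

## Compound list

1 | 1-(3,4,5-trimethoxyphenyl)propan-1-one | CCC(=O)c1cc(OC)c(OC)c(OC)c1 | starting material
2 | ethyl bromoacetate | CCOC(=O)CBr | starting material
3 | ethyl 3-methyl-4-oxo-4-(3,4,5-trimethoxyphenyl)butanoate (racemic) | CCOC(=O)CC(C)C(=O)c1cc(OC)c(OC)c(OC)c1 | intermediate
4 | ethyl formate | CCOC=O | starting material
5 | ethyl 2-formyl-3-methyl-4-oxo-4-(3,4,5-trimethoxyphenyl)butanoate (mixture of diastereomers and enol forms, not isolated) | CCOC(=O)C(C=O)C(C)C(=O)c1cc(OC)c(OC)c(OC)c1 | intermediate
6 | ethyl 4-methyl-5-(3,4,5-trimethoxyphenyl)furan-3-carboxylate | CCOC(=O)c1coc(-c2cc(OC)c(OC)c(OC)c2)c1C | intermediate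
7 | [4-methyl-5-(3,4,5-trimethoxyphenyl)furan-3-yl]methanol | OCc1coc(-c2cc(OC)c(OC)c(OC)c2)c1C | intermediate
8 | 4-(bromomethyl)-3-methyl-2-(3,4,5-trimethoxyphenyl)furan | BrCc1coc(-c2cc(OC)c(OC)c(OC)c2)c1C | intermediate
9 | 2-bromoprop-2-en-1-ol | C=C(Br)CO | starting material
10 | [(2-bromoprop-2-en-1-yl)oxy](tert-butyl)dimethylsilane | C=C(Br)CO[Si](C)(C)C(C)(C)C | intermediate
11 | (3-{[tert-butyl(dimethyl)silyl]oxy}prop-1-en-2-yl)lithium (not isolated) | [Li]C(=C)CO[Si](C)(C)C(C)(C)C | intermediate
12 | bromo(3-{[tert-butyl(dimethyl)silyl]oxy}prop-1-en-2-yl)magnesium (not isolated) | Br[Mg]C(=C)CO[Si](C)(C)C(C)(C)C | intermediate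
13 | tert-butyl(dimethyl)[(2-{[4-methyl-5-(3,4,5-trimethoxyphenyl)furan-3-yl]methyl}prop-2-en-1-yl)oxy]silane | C=C(Cc1coc(-c2cc(OC)c(OC)c(OC)c2)c1C)CO[Si](C)(C)C(C)(C)C | intermediate
14 | acrolein (prop-2-enal) | C=CC=O | starting material
15 | [3-(2-{[tert-butyl(dimethyl)silyl]oxymethyl}prop-2-en-1-yl)-4-methyl-5-(3,4,5-trimethoxyphenyl)furan-2-yl]lithium (not isolated) | [Li]c1oc(-c2cc(OC)c(OC)c(OC)c2)c(C)c1CC(=C)CO[Si](C)(C)C(C)(C)C | intermediate
16 | 1-[3-(2-{[tert-butyl(dimethyl)silyl]oxymethyl}prop-2-en-1-yl)-4-methyl-5-(3,4,5-trimethoxyphenyl)furan-2-yl]prop-2-en-1-ol (racemic) | C=CC(O)c1oc(-c2cc(OC)c(OC)c(OC)c2)c(C)c1CC(=C)CO[Si](C)(C)C(C)(C)C | intermediate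
17 | 1-[3-(2-{[tert-butyl(dimethyl)silyl]oxymethyl}prop-2-en-1-yl)-4-methyl-5-(3,4,5-trimethoxyphenyl)furan-2-yl]prop-2-en-1-one | C=CC(=O)c1oc(-c2cc(OC)c(OC)c(OC)c2)c(C)c1CC(=C)CO[Si](C)(C)C(C)(C)C | intermediate
18 | 5-({[tert-butyl(dimethyl)silyl]oxy}methyl)-3-methyl-2-(3,4,5-trimethoxyphenyl)-1-benzofuran-7(4H)-one (not isolated) | O=C1C=C(CO[Si](C)(C)C(C)(C)C)Cc2c(C)c(-c3cc(OC)c(OC)c(OC)c3)oc21 | intermediate
19 | 5-({[tert-butyl(dimethyl)silyl]oxy}methyl)-3-methyl-2-(3,4,5-trimethoxyphenyl)-1-benzofuran-7-ol | CC(C)(C)[Si](C)(C)OCc1cc(O)c2oc(-c3cc(OC)c(OC)c(OC)c3)c(C)c2c1 | intermediate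
20 | tert-butyl{[7-methoxy-3-methyl-2-(3,4,5-trimethoxyphenyl)-1-benzofuran-5-yl]methoxy}dimethylsilane | COc1cc(CO[Si](C)(C)C(C)(C)C)cc2c(C)c(-c3cc(OC)c(OC)c(OC)c3)oc12 | intermediate
21 | [7-methoxy-3-methyl-2-(3,4,5-trimethoxyphenyl)-1-benzofuran-5-yl]methanol | COc1cc(CO)cc2c(C)c(-c3cc(OC)c(OC)c(OC)c3)oc12 | intermediate
22 | 7-methoxy-3-methyl-2-(3,4,5-trimethoxyphenyl)-1-benzofuran-5-carbaldehyde (ocophyllal B) | COc1cc(-c2oc3c(OC)cc(C=O)cc3c2C)cc(OC)c1OC | target

## Step count and risks

Total steps: 12. Longest linear sequence: 11 steps (steps 1–4 and 6–12); step 5 prepares the side fragment.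

Steps least certain to work:

**Step 9 (key step).** Ring closure may be outrun by cross-metathesis, oligomerisation or conjugate addition of the vinyl ketone. Turnover may also stall because both alkenes are reluctant partners, one electron-poor and one 1,1-disubstituted. Fallback, setting out from 16: the order of oxidation and ring closure is exchanged. The allylic alcohol 16, whose carbinol-bearing alkene is a much better metathesis partner than the enone, is closed with the same ruthenium catalyst to 5-({[tert-butyl(dimethyl)silyl]oxy}methyl)-3-methyl-2-(3,4,5-trimethoxyphenyl)-4,7-dihydro-1-benzofuran-7-ol F1. F1 is oxidised without delay and under neutral conditions (MnO2, CH2Cl2) to the dienone 18, which tautomerises; the fallback rejoins the route at 19. It also avoids isolating the vinyl ketone 17. Its own hazard is acid-induced loss of water from F1, which must therefore not be stored or exposed to acid.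

**Step 6.** The 2-metallated allyl silyl ether may be lost before it couples, by a shift of the silyl group from oxygen to the carbanionic carbon or by β-elimination of silanolate to an allene. The activated bromide 8 may also homocouple. Fallback, setting out from 8: the polarity is reversed so that no alkenyl anion is needed. Zinc (Zn dust, LiCl, THF) is inserted into 8 to give bromo{[4-methyl-5-(3,4,5-trimethoxyphenyl)furan-3-yl]methyl}zinc F2. F2 is joined to the alkenyl bromide 10 in a Negishi coupling catalysed by Pd(PPh3)4, rejoining the route at 13.

**Step 7.** Deprotonation may go astray, to the doubly activated (furylic and allylic) methylene or to an aryl position next to a methoxy group, and acrolein may add in the conjugate sense or polymerise. Fallback, setting out from 13: the position is fixed by a halogen. Electrophilic bromination of the free furan α-position with N-bromosuccinimide (THF, −40 °C) gives ({2-[(2-bromo-4-methyl-5-(3,4,5-trimethoxyphenyl)furan-3-yl)methyl]prop-2-en-1-yl}oxy)(tert-butyl)dimethylsilane F3. Bromine–lithium exchange with n-BuLi at −78 °C, much faster than any deprotonation, then gives 15, where the route is rejoined before the addition of 14.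

**Step 2.** The Claisen formylation of a simple ester methylene may be slow or may be diverted by the more acidic ketone, whose enolate ties up the base. Fallback, setting out from 3: the ester methylene is aminomethylenated instead of formylated. Heating 3 with tert-butoxybis(dimethylamino)methane in toluene gives ethyl 2-[(dimethylamino)methylidene]-3-methyl-4-oxo-4-(3,4,5-trimethoxyphenyl)butanoate F4; the tertiary ketone α-carbon cannot condense. Aqueous HCl in THF then hydrolyses the enamine to 5 and cyclises it, rejoining the route at 6.

## Further compounds

F1 | step 9 | 5-({[tert-butyl(dimethyl)silyl]oxy}methyl)-3-methyl-2-(3,4,5-trimethoxyphenyl)-4,7-dihydro-1-benzofuran-7-ol (racemic) | OC1C=C(CO[Si](C)(C)C(C)(C)C)Cc2c(C)c(-c3cc(OC)c(OC)c(OC)c3)oc21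
F2 | step 6 | bromo{[4-methyl-5-(3,4,5-trimethoxyphenyl)furan-3-yl]methyl}zinc | Br[Zn]Cc1coc(-c2cc(OC)c(OC)c(OC)c2)c1C
F3 | step 7 | ({2-[(2-bromo-4-methyl-5-(3,4,5-trimethoxyphenyl)furan-3-yl)methyl]prop-2-en-1-yl}oxy)(tert-butyl)dimethylsilane | Brc1oc(-c2cc(OC)c(OC)c(OC)c2)c(C)c1CC(=C)CO[Si](C)(C)C(C)(C)C
F4 | step 2 | ethyl 2-[(dimethylamino)methylidene]-3-methyl-4-oxo-4-(3,4,5-trimethoxyphenyl)butanoate (racemic, alkene geometry not defined, either isomer serves) | CCOC(=O)C(=CN(C)C)C(C)C(=O)c1cc(OC)c(OC)c(OC)c1
A1 | alternative 1 | trans-2-[7-methoxy-3-methyl-2-(3,4,5-trimethoxyphenyl)-2,3-dihydro-1-benzofuran-5-yl]-1,3-dioxolane (racemic, one enantiomer drawn) | COc1cc([C@@H]2Oc3c(OC)cc(C4OCCO4)cc3[C@H]2C)cc(OC)c1OC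
A2 | alternative 1 | 4-(1,3-dioxolan-2-yl)-2-methoxy-6-[1-(4-methylbenzenesulfonyl)ethyl]phenol (racemic) | COc1cc(C2OCCO2)cc(C(C)S(=O)(=O)c2ccc(C)cc2)c1O
A3 | alternative 1 | dimethyl[(3,4,5-trimethoxyphenyl)methyl]sulfonium bromide | C[S+](C)Cc1cc(OC)c(OC)c(OC)c1.[Br-]
A4 | alternative 2 | 5-(diethoxymethyl)-3-methyl-2-(3,4,5-trimethoxyphenyl)-1-benzofuran-7-ol | CCOC(OCC)c1cc(O)c2oc(-c3cc(OC)c(OC)c(OC)c3)c(C)c2c1
A5 | alternative 2 | methyl 3,4-dimethyl-5-(3,4,5-trimethoxyphenyl)furan-2-carboxylate | COC(=O)c1oc(-c2cc(OC)c(OC)c(OC)c2)c(C)c1C
A6 | alternative 2 | [(E)-3,3-diethoxyprop-1-ene-1-sulfinyl]benzene (racemic at sulfur) | CCOC(OCC)/C=C/S(=O)c1ccccc1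
A7 | alternative 3 | methyl 7-acetoxy-3-methyl-2-(3,4,5-trimethoxyphenyl)-1-benzofuran-5-carboxylate | COC(=O)c1cc(OC(C)=O)c2oc(-c3cc(OC)c(OC)c(OC)c3)c(C)c2c1
A8 | alternative 3 | (3E)-3-(methoxycarbonyl)-4-[4-methyl-5-(3,4,5-trimethoxyphenyl)furan-3-yl]but-3-enoic acid | COC(=O)/C(CC(=O)O)=C/c1coc(-c2cc(OC)c(OC)c(OC)c2)c1C
A9 | alternative 3 | 4-methyl-5-(3,4,5-trimethoxyphenyl)furan-3-carbaldehyde | O=Cc1coc(-c2cc(OC)c(OC)c(OC)c2)c1C
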